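**Retrosynthetic overview**
1. Target 31 comes from hexaol 30 by one tin-templated double angeloylation (O3, O10); 30 comes from enone 28 by 1,3-syn reduction (C10 controls C8).
2. 28 comes from alkenyl triflate 26 and lactol 15 (from L-malic acid) by a photochemical decatungstate/nickel C–H alkenylation that forms C7–C8.
3. 26 comes from (R)-carvone: Luche/Mitsunobu (O5, brings in acid 10), isopropenyl to enol triflate, singlet-oxygen ene reaction (O4), hydroxyl-directed dihydroxylation (O2, O3).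
4. Acid 10 comes from (R)-lactic acid: Seebach acetal, enolate C-acylation, methylenation, lactonisation, carboxyl-directed hydrogenation (C3), kinetic ethylation (C5).
5. Rings: the cyclohexane is bought with carvone and never opened; the oxane (lactone) ring is closed in step 4, before the fragments are joined.

Assumption and conventions: the SMILES is taken as the full definition of the target (both 2-methylbut-2-enoates Z, i.e. angelates); locants in the Why lines use bisabolane numbering (ring C1–C6, C1 bears the side chain, C4 the methyl; side chain C7–C11; C14 = exocyclic CH2); "ester of acid 10" means the (2S,3S,5S)-5-ethyl-2,3-dimethyl-6-oxooxane-2-carboxylate; Tf = trifluoromethanesulfonyl.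

**Route**

Step 1
Reactants: 1 (R)-lactic acid
Product: 2 (2R,5R)-2-tert-butyl-5-methyl-1,3-dioxolan-4-one
Conditions: pivalaldehyde, TsOH·H2O (cat.), pentane, reflux (Dean–Stark); crystallisation from pentane, −78 °C
Reagents that add atoms: pivalaldehyde, CC(C)(C)C=O
Why: Acid-catalysed acetalisation (Seebach self-regeneration of stereocentres); the lactic acid centre steers the new acetal centre to the cis isomer, which is purified by crystallisation.

Step 2
Reactants: 2 (2R,5R)-2-tert-butyl-5-methyl-1,3-dioxolan-4-one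
Product: 4 methyl 4-[(2R,4S)-2-tert-butyl-4-methyl-5-oxo-1,3-dioxolan-4-yl]-4-oxobutanoate, via lithium enolate 3 (not isolated)
Conditions: LiN(iPr)2, THF, −78 °C; enolate added to ClC(O)CH2CH2CO2Me (1.5 equiv), THF, −78 °C
Reagents that add atoms: methyl 4-chloro-4-oxobutanoate, COC(=O)CCC(Cl)=O
Why: Enolate C-acylation in which the acid chloride enters anti to the tert-butyl group, so the quaternary carbon (C2 of the later lactone) is formed with the configuration dictated by lactic acid; inverse addition limits proton transfer to the more acidic product.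

Step 3
Reactants: 4 methyl 4-[(2R,4S)-2-tert-butyl-4-methyl-5-oxo-1,3-dioxolan-4-yl]-4-oxobutanoate
Product: 5 methyl 4-[(2R,4S)-2-tert-butyl-4-methyl-5-oxo-1,3-dioxolan-4-yl]pent-4-enoate
Conditions: Zn, CH2Br2, TiCl4, THF/CH2Cl2, 0 → 20 °C
Reagents that add atoms: dibromomethane, BrCBr
Why: Takai–Lombardo methylenation, a non-basic methylene transfer that works on hindered enolisable ketones and leaves the ester and the acetal untouched.

Step 4
Reactants: 5 methyl 4-[(2R,4S)-2-tert-butyl-4-methyl-5-oxo-1,3-dioxolan-4-yl]pent-4-enoate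
Product: 7 (2S)-2-methyl-3-methylidene-6-oxooxane-2-carboxylic acid, via hydroxy acid ester 6 (not isolated)
Conditions: CF3CO2H/H2O 9:1, 20 °C; then TsOH·H2O (cat.), toluene, 80 °C
Reagents that add atoms: none
Why: Acetal hydrolysis followed by acid-catalysed lactonisation (transesterification of the tertiary alcohol onto the methyl ester) closes the six-membered lactone without touching the quaternary centre.

Step 5
Reactants: 7 (2S)-2-methyl-3-methylidene-6-oxooxane-2-carboxylic acid
Product: 8 (2S,3S)-2,3-dimethyl-6-oxooxane-2-carboxylic acid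
Conditions: H2 (30 bar), [Rh(nbd)(dppb)]BF4 (5 mol%), Et3N (1 equiv), CH2Cl2/MeOH, 20 °C
Reagents that add atoms: none
Why: Carboxylate-directed homogeneous hydrogenation: rhodium bound to the carboxylate delivers H2 to the exocyclic alkene from the carboxyl face, so the new C3 methyl ends cis to the C2 methyl (3S).

Step 6
Reactants: 8 (2S,3S)-2,3-dimethyl-6-oxooxane-2-carboxylic acid
Product: 10 (2S,3S,5S)-5-ethyl-2,3-dimethyl-6-oxooxane-2-carboxylic acid, via dilithium enolate carboxylate 9 (not isolated)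
Conditions: LiN(iPr)2 (2.2 equiv), THF, −78 °C; EtI, DMPU, −78 → −40 °C; aq. HCl
Reagents that add atoms: iodoethane, CCI
Why: Kinetic lactone enolate alkylation: ethyl iodide attacks axially on the face opposite the C3 methyl to give the trans-3,5 (5S) product, which is the less stable epimer and is therefore kept away from enolising base in all later steps.

Step 7
Reactants: 11 (S)-malic acid
Product: 12 2-[(4S)-2,2-dimethyl-5-oxo-1,3-dioxolan-4-yl]acetic acid
Conditions: 2,2-dimethoxypropane, TsOH·H2O (cat.), 20 °C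
Reagents that add atoms: 2,2-dimethoxypropane, COC(C)(C)OC
Why: Acetonide (dioxolanone) formation at the alpha-hydroxy acid unit differentiates the two carboxyl groups; the stereocentre (later C10) is untouched.

Step 8
Reactants: 12 2-[(4S)-2,2-dimethyl-5-oxo-1,3-dioxolan-4-yl]acetic acid
Product: 14 (4S)-4-hydroxy-5,5-dimethyloxolan-2-one, via dihydroxy acid 13 (not isolated)
Conditions: MeMgBr (5 equiv), THF, −20 → 20 °C; then 2 M HCl, 20 °C
Reagents that add atoms: methylmagnesium bromide, C[Mg]Br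
Why: Double Grignard addition to the activated dioxolanone carbonyl (the magnesium carboxylate is inert) builds the C11 dimethyl carbinol, and acidic work-up lactonises the dihydroxy acid; C10 comes unchanged from malic acid.

Step 9
Reactants: 14 (4S)-4-hydroxy-5,5-dimethyloxolan-2-one
Product: 15 (4S)-5,5-dimethyloxolane-2,4-diol (lactol, anomer mixture)
Conditions: iBu2AlH (2.2 equiv), CH2Cl2, −78 °C
Reagents that add atoms: none
Why: Partial reduction of the lactone to the lactol with iBu2AlH at low temperature; the first equivalent is consumed by the free hydroxyl.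

Step 10
Reactants: 16 (R)-carvone
Product: 17 (1R,5R)-2-methyl-5-(prop-1-en-2-yl)cyclohex-2-en-1-ol (cis-carveol)
Conditions: NaBH4, CeCl3·7H2O, MeOH, 0 °C
Reagents that add atoms: none
Why: Luche 1,2-reduction; axial hydride attack gives the cis alcohol.

Step 11
Reactants: 17 (1R,5R)-cis-carveol; 10 (2S,3S,5S)-5-ethyl-2,3-dimethyl-6-oxooxane-2-carboxylic acid
Product: 18 (1S,5R)-2-methyl-5-(prop-1-en-2-yl)cyclohex-2-en-1-yl ester of acid 10
Conditions: PPh3, DIAD, toluene, 0 → 20 °C
Reagents that add atoms: none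
Why: Mitsunobu esterification with inversion at the allylic carbinol gives the trans ester and sets the C5 oxygen configuration; the alpha-acyloxy acid is acidic enough for clean activation.

Step 12
Reactants: 18 (1S,5R)-2-methyl-5-(prop-1-en-2-yl)cyclohex-2-en-1-yl ester of acid 10
Product: 20 (1S,5R)-5-acetyl-2-methylcyclohex-2-en-1-yl ester of acid 10, via vicinal diol 19 (not isolated)
Conditions: OsO4 (2 mol%), NaIO4 (4 equiv), 2,6-lutidine, 1,4-dioxane/H2O 3:1, 20 °C
Reagents that add atoms: osmium tetroxide, O=[Os](=O)(=O)=O (oxygen donor, regenerated by sodium periodate, [Na+].[O-]I(=O)(=O)=O)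
Why: Lemieux–Johnson cleavage; OsO4 attacks the unhindered 1,1-disubstituted alkene in preference to the ring alkene, which is trisubstituted, shielded and deactivated by the allylic acyloxy group.

Step 13
Reactants: 20 (1S,5R)-5-acetyl-2-methylcyclohex-2-en-1-yl ester of acid 10
Product: 22 (1S,5R)-2-methyl-5-[1-(TfO)ethenyl]cyclohex-2-en-1-yl ester of acid 10, via potassium enolate 21 (not isolated)
Conditions: KN(SiMe3)2 (1.05 equiv), THF, −78 °C; PhNTf2, −78 → 0 °C
Reagents that add atoms: N-phenylbis(trifluoromethanesulfonimide), O=S(=O)(N(c1ccccc1)S(=O)(=O)C(F)(F)F)C(F)(F)F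
Why: Kinetic deprotonation at the acetyl methyl and O-triflation of the enolate (enol triflate formation); the tertiary lactone alpha-CH is far less acidic and is not touched at −78 °C.

Step 14
Reactants: 22 (1S,5R)-2-methyl-5-[1-(TfO)ethenyl]cyclohex-2-en-1-yl ester of acid 10
Product: 24 (1S,2S,5S)-2-hydroxy-2-methyl-5-[1-(TfO)ethenyl]cyclohex-3-en-1-yl ester of acid 10, via allylic hydroperoxide 23 (not isolated)
Conditions: O2, meso-tetraphenylporphyrin (1 mol%), white LEDs, CH2Cl2, −20 °C; then PPh3, −20 → 20 °C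
Reagents that add atoms: dioxygen, O=O
Why: Schenck ene reaction of singlet oxygen (photochemical C4–O bond formation): oxygen adds to C4 on the face opposite the pseudoaxial C5 acyloxy group and abstracts the axial C2–H on the same face, giving the tertiary hydroperoxide with the alkene moved to C2=C3, and PPh3 reduces it at once; the electron-poor enol triflate does not react with singlet oxygen, and the exocyclic-methylene regioisomer is the expected minor by-product.

Step 15
Reactants: 24 (1S,2S,5S)-2-hydroxy-2-methyl-5-[1-(TfO)ethenyl]cyclohex-3-en-1-yl ester of acid 10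
Product: 26 (1S,2S,3S,4S,5S)-2,3,4-trihydroxy-2-methyl-5-[1-(TfO)ethenyl]cyclohexyl ester of acid 10, via osmate ester 25 (not isolated)
Conditions: OsO4 (1.05 equiv), TMEDA (1.1 equiv), CH2Cl2, −78 °C; then aq. NaHSO3, THF, 20 °C
Reagents that add atoms: osmium tetroxide, O=[Os](=O)(=O)=O
Why: Donohoe hydroxyl-directed dihydroxylation: the OsO4·TMEDA complex is hydrogen-bonded by the tertiary allylic alcohol and adds syn to it (also the face away from the acyloxy group), setting C2 and C3; the enol triflate is inert at −78 °C.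

Step 16
Reactants: 26 (1S,2S,3S,4S,5S)-2,3,4-trihydroxy-2-methyl-5-[1-(TfO)ethenyl]cyclohexyl ester of acid 10; 15 (4S)-5,5-dimethyloxolane-2,4-diol
Product: 28 (1S,2S,3S,4S,5R)-2,3,4-trihydroxy-5-[(5S)-5,6-dihydroxy-6-methyl-3-oxohept-1-en-2-yl]-2-methylcyclohexyl ester of acid 10, via cyclic hemiketal 27 (not isolated)
Conditions: (Bu4N)4[W10O32] (2 mol%), NiBr2(dme) (10 mol%), 4,4′-di-tert-butyl-2,2′-bipyridine (10 mol%), K3PO4 (1.5 equiv), 15 (3 equiv), MeCN, 390 nm LEDs, 25 °C
Reagents that add atoms: none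
Why: Proposed new method: decatungstate/nickel dual photocatalytic C–H alkenylation of a lactol, in which photoexcited decatungstate abstracts the hydridic anomeric C–H of 15 (the weakest, doubly oxygen-activated C–H present; the open hydroxy-aldehyde tautomer gives the equivalent acyl radical), the radical is captured by the alkenylnickel species from oxidative addition of triflate 26 to zerovalent nickel, and reductive elimination from trivalent nickel forms C7–C8, after which hemiketal 27 opens to enone 28 (no stereocentre is made here, and 15 is used in excess so that hydrogen abstraction from 26 does not compete); the closest known reaction type is decatungstate/nickel C–H arylation of ethers, acetals and aldehydes with aryl halides, which has not been shown for lactol C–H bonds or alkenyl triflates.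

Step 17
Reactants: 28 (1S,2S,3S,4S,5R)-2,3,4-trihydroxy-5-[(5S)-5,6-dihydroxy-6-methyl-3-oxohept-1-en-2-yl]-2-methylcyclohexyl ester of acid 10
Product: 30 (1S,2S,3S,4S,5R)-2,3,4-trihydroxy-2-methyl-5-[(3R,5S)-3,5,6-trihydroxy-6-methylhept-1-en-2-yl]cyclohexyl ester of acid 10, via diethylboron chelate 29 (not isolated)
Conditions: Et2BOMe (4 equiv), THF/MeOH 4:1, −78 °C; NaBH4, −78 °C; then MeOH, co-evaporation
Reagents that add atoms: none
Why: Narasaka–Prasad reduction: the boron chelate between the C10 hydroxyl and the C8 ketone is reduced by external axial hydride delivery to the 1,3-syn diol (8R, controlled by C10), and boron activation favours 1,2- over 1,4-reduction of the enone.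

Step 18
Reactants: 30 (1S,2S,3S,4S,5R)-2,3,4-trihydroxy-2-methyl-5-[(3R,5S)-3,5,6-trihydroxy-6-methylhept-1-en-2-yl]cyclohexyl ester of acid 10
Product: 31 CNP0148734.1 (target)
Conditions: Me2SnCl2 (10 mol%), iPr2NEt (3 equiv), angelic anhydride (2.3 equiv), THF, 0 → 25 °C
Reagents that add atoms: angelic anhydride, C/C=C(/C)C(=O)OC(=O)/C(C)=C\C
Why: Tin-templated regioselective acylation: Me2SnCl2 forms stannylene acetals only at the two vicinal diol units (ring cis-C2/C3 and side-chain C10/C11) and activates the equatorial O3 and the secondary O10, while the isolated C8–OH, the axial C2–OH and the tertiary hydroxyls stay free; the equatorial C3 ester is also the thermodynamically preferred acyl position, and the base-mild conditions avoid angelate-to-tiglate isomerisation.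

**Compound list**
1 | (R)-lactic acid | C[C@@H](O)C(=O)O | starting material
2 | (2R,5R)-2-tert-butyl-5-methyl-1,3-dioxolan-4-one | C[C@H]1O[C@@H](C(C)(C)C)OC1=O | intermediate
3 | lithium enolate of 2 | CC1=C([O-])O[C@H](C(C)(C)C)O1.[Li+] | intermediate (not isolated)
4 | methyl 4-[(2R,4S)-2-tert-butyl-4-methyl-5-oxo-1,3-dioxolan-4-yl]-4-oxobutanoate | C[C@@]1(C(=O)CCC(=O)OC)O[C@@H](C(C)(C)C)OC1=O | intermediate
5 | methyl 4-[(2R,4S)-2-tert-butyl-4-methyl-5-oxo-1,3-dioxolan-4-yl]pent-4-enoate | C[C@@]1(C(=C)CCC(=O)OC)O[C@@H](C(C)(C)C)OC1=O | intermediate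
6 | (2S)-2-hydroxy-6-methoxy-2-methyl-3-methylidene-6-oxohexanoic acid | OC(=O)[C@@](C)(O)C(=C)CCC(=O)OC | intermediate (not isolated)
7 | (2S)-2-methyl-3-methylidene-6-oxooxane-2-carboxylic acid | OC(=O)[C@@]1(C)OC(=O)CCC1=C | intermediate
8 | (2S,3S)-2,3-dimethyl-6-oxooxane-2-carboxylic acid | OC(=O)[C@@]1(C)OC(=O)CC[C@@H]1C | intermediate
9 | dilithium enolate carboxylate of 8 | [Li+].[Li+].[O-]C(=O)[C@@]1(C)OC([O-])=CC[C@@H]1C | intermediate (not isolated)
10 | (2S,3S,5S)-5-ethyl-2,3-dimethyl-6-oxooxane-2-carboxylic acid | OC(=O)[C@@]1(C)OC(=O)[C@@H](CC)C[C@@H]1C | intermediate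
11 | (S)-malic acid | OC(=O)C[C@H](O)C(=O)O | starting material
12 | 2-[(4S)-2,2-dimethyl-5-oxo-1,3-dioxolan-4-yl]acetic acid | OC(=O)C[C@@H]1OC(C)(C)OC1=O | intermediate
13 | (3S)-3,4-dihydroxy-4-methylpentanoic acid | OC(=O)C[C@H](O)C(C)(C)O | intermediate (not isolated)
14 | (4S)-4-hydroxy-5,5-dimethyloxolan-2-one | O=C1C[C@H](O)C(C)(C)O1 | intermediate
15 | (4S)-5,5-dimethyloxolane-2,4-diol (anomer mixture) | OC1C[C@H](O)C(C)(C)O1 | intermediate
16 | (R)-carvone | CC(=C)[C@H]1CC(=O)C(C)=CC1 | starting material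
17 | (1R,5R)-2-methyl-5-(prop-1-en-2-yl)cyclohex-2-en-1-ol | CC(=C)[C@H]1C[C@@H](O)C(C)=CC1 | intermediate
18 | (1S,5R)-2-methyl-5-(prop-1-en-2-yl)cyclohex-2-en-1-yl (2S,3S,5S)-5-ethyl-2,3-dimethyl-6-oxooxane-2-carboxylate | CC(=C)[C@H]1C[C@H](OC(=O)[C@@]2(C)OC(=O)[C@@H](CC)C[C@@H]2C)C(C)=CC1 | intermediate
19 | (1S,5R)-5-(1,2-dihydroxypropan-2-yl)-2-methylcyclohex-2-en-1-yl ester of acid 10 (carbinol epimers) | CC(O)(CO)[C@H]1C[C@H](OC(=O)[C@@]2(C)OC(=O)[C@@H](CC)C[C@@H]2C)C(C)=CC1 | intermediate (not isolated)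
20 | (1S,5R)-5-acetyl-2-methylcyclohex-2-en-1-yl ester of acid 10 | CC(=O)[C@H]1C[C@H](OC(=O)[C@@]2(C)OC(=O)[C@@H](CC)C[C@@H]2C)C(C)=CC1 | intermediate
21 | potassium enolate of 20 (at the acetyl methyl) | [K+].C=C([O-])[C@H]1C[C@H](OC(=O)[C@@]2(C)OC(=O)[C@@H](CC)C[C@@H]2C)C(C)=CC1 | intermediate (not isolated)
22 | (1S,5R)-2-methyl-5-[1-(trifluoromethanesulfonyloxy)ethenyl]cyclohex-2-en-1-yl ester of acid 10 | C=C(OS(=O)(=O)C(F)(F)F)[C@H]1C[C@H](OC(=O)[C@@]2(C)OC(=O)[C@@H](CC)C[C@@H]2C)C(C)=CC1 | intermediate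
23 | (1S,2S,5S)-2-hydroperoxy-2-methyl-5-[1-(trifluoromethanesulfonyloxy)ethenyl]cyclohex-3-en-1-yl ester of acid 10 | C=C(OS(=O)(=O)C(F)(F)F)[C@H]1C[C@H](OC(=O)[C@@]2(C)OC(=O)[C@@H](CC)C[C@@H]2C)[C@@](C)(OO)C=C1 | intermediate (not isolated)
24 | (1S,2S,5S)-2-hydroxy-2-methyl-5-[1-(trifluoromethanesulfonyloxy)ethenyl]cyclohex-3-en-1-yl ester of acid 10 | C=C(OS(=O)(=O)C(F)(F)F)[C@H]1C[C@H](OC(=O)[C@@]2(C)OC(=O)[C@@H](CC)C[C@@H]2C)[C@@](C)(O)C=C1 | intermediate
25 | cyclic osmate ester of 26 at the two new oxygens (TMEDA complex) | C=C(OS(=O)(=O)C(F)(F)F)[C@H]1C[C@H](OC(=O)[C@@]2(C)OC(=O)[C@@H](CC)C[C@@H]2C)[C@@](C)(O)[C@@H](O[Os]3(=O)=O)[C@H]1O3.CN(C)CCN(C)C | intermediate (not isolated)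
26 | (1S,2S,3S,4S,5S)-2,3,4-trihydroxy-2-methyl-5-[1-(trifluoromethanesulfonyloxy)ethenyl]cyclohexyl ester of acid 10 | C=C(OS(=O)(=O)C(F)(F)F)[C@H]1C[C@H](OC(=O)[C@@]2(C)OC(=O)[C@@H](CC)C[C@@H]2C)[C@@](C)(O)[C@@H](O)[C@H]1O | intermediate
27 | cyclic hemiketal of 28 (2-alkenyl-2,4-dihydroxy-5,5-dimethyloxolane, anomer mixture) | C=C(C3(O)C[C@H](O)C(C)(C)O3)[C@H]1C[C@H](OC(=O)[C@@]2(C)OC(=O)[C@@H](CC)C[C@@H]2C)[C@@](C)(O)[C@@H](O)[C@H]1O | intermediate (not isolated)
28 | (1S,2S,3S,4S,5R)-2,3,4-trihydroxy-5-[(5S)-5,6-dihydroxy-6-methyl-3-oxohept-1-en-2-yl]-2-methylcyclohexyl ester of acid 10 | C=C(C(=O)C[C@H](O)C(C)(C)O)[C@H]1C[C@H](OC(=O)[C@@]2(C)OC(=O)[C@@H](CC)C[C@@H]2C)[C@@](C)(O)[C@@H](O)[C@H]1O | intermediate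
29 | O10-diethylboryl chelate of 28 | C=C(C(=O)C[C@H](OB(CC)CC)C(C)(C)O)[C@H]1C[C@H](OC(=O)[C@@]2(C)OC(=O)[C@@H](CC)C[C@@H]2C)[C@@](C)(O)[C@@H](O)[C@H]1O | intermediate (not isolated)
30 | (1S,2S,3S,4S,5R)-2,3,4-trihydroxy-2-methyl-5-[(3R,5S)-3,5,6-trihydroxy-6-methylhept-1-en-2-yl]cyclohexyl ester of acid 10 | C=C([C@H](O)C[C@H](O)C(C)(C)O)[C@H]1C[C@H](OC(=O)[C@@]2(C)OC(=O)[C@@H](CC)C[C@@H]2C)[C@@](C)(O)[C@@H](O)[C@H]1O | intermediate
31 | (1S,2R,3S,4S,5R)-2,4-dihydroxy-2-methyl-3-{[(2Z)-2-methylbut-2-enoyl]oxy}-5-[(3R,5S)-3,6-dihydroxy-6-methyl-5-{[(2Z)-2-methylbut-2-enoyl]oxy}hept-1-en-2-yl]cyclohexyl (2S,3S,5S)-5-ethyl-2,3-dimethyl-6-oxooxane-2-carboxylate | C=C([C@H](O)C[C@H](OC(=O)/C(C)=C\C)C(C)(C)O)[C@H]1C[C@H](OC(=O)[C@@]2(C)OC(=O)[C@@H](CC)C[C@@H]2C)[C@@](C)(O)[C@@H](OC(=O)/C(C)=C\C)[C@H]1O | target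

**Step count**
Total: 18 steps. Longest linear sequence: 14 steps (steps 1–6, then 11–18).

**Three steps most likely to fail, with fallbacks**

Step 14 (ene regiochemistry; the exocyclic-methylene isomer may compete). The fallback sets out from 22. Electrochemical allylic C–H oxidation (Cl4NHPI cat., tBuOOH, pyridine, LiClO4, acetone, carbon anode, constant current) oxidises the only unhindered allylic CH2 (C2) to the enone (1S,5R)-2-methyl-4-oxo-5-[1-(TfO)ethenyl]cyclohex-2-en-1-yl ester of acid 10 F1. LiBH(sBu)3 in THF at −78 °C then reduces the carbonyl 1,2 from the face opposite the neighbouring C1 substituent to the cis allylic alcohol (1S,4R,5S)-4-hydroxy-2-methyl-5-[1-(TfO)ethenyl]cyclohex-2-en-1-yl ester of acid 10 F2. OsO4·TMEDA dihydroxylation, now directed by the C2 hydroxyl and again anti to the acyloxy group, gives triol 26, where the route is rejoined (step 15 is skipped).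

Step 16 (the proposed new coupling). The fallback uses known chemistry and sets out from 26 and 15. A Nozaki–Hiyama–Kishi coupling (CrCl2 in excess, NiCl2 cat., DMF) of the alkenyl triflate with the open hydroxy-aldehyde form of the lactol gives the allylic alcohol as the C8-epimer mixture of 30 F3. MnO2 in CH2Cl2 then oxidises only the allylic C8 hydroxyl and returns enone 28, where the route is rejoined before step 17.

Step 18 (site selectivity among six hydroxyls). The fallback sets out from 30. TBSCl (1.1 equiv), imidazole, DMF, −20 °C silylates the least hindered secondary hydroxyl (allylic C8–OH; O3 and O10 are flanked by quaternary carbons and O2 is axial) to give the 8-O-tert-butyldimethylsilyl ether of 30 F4. Angelic acid, 2,4,6-trichlorobenzoyl chloride and Et3N in toluene at 75 °C then acylate O3 and O10 to give the 8-O-tert-butyldimethylsilyl ether of 31 F5. HF·pyridine in THF removes the silyl group and gives target 31.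

**Further compounds**
F1 | step 14 | (1S,5R)-2-methyl-4-oxo-5-[1-(trifluoromethanesulfonyloxy)ethenyl]cyclohex-2-en-1-yl ester of acid 10 | C=C(OS(=O)(=O)C(F)(F)F)[C@H]1C[C@H](OC(=O)[C@@]2(C)OC(=O)[C@@H](CC)C[C@@H]2C)C(C)=CC1=O
F2 | step 14 | (1S,4R,5S)-4-hydroxy-2-methyl-5-[1-(trifluoromethanesulfonyloxy)ethenyl]cyclohex-2-en-1-yl ester of acid 10 | C=C(OS(=O)(=O)C(F)(F)F)[C@H]1C[C@H](OC(=O)[C@@]2(C)OC(=O)[C@@H](CC)C[C@@H]2C)C(C)=C[C@H]1O
F3 | step 16 | C8-epimer mixture of 30 | C=C(C(O)C[C@H](O)C(C)(C)O)[C@H]1C[C@H](OC(=O)[C@@]2(C)OC(=O)[C@@H](CC)C[C@@H]2C)[C@@](C)(O)[C@@H](O)[C@H]1O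
F4 | step 18 | 8-O-tert-butyldimethylsilyl ether of 30 | C=C([C@H](O[Si](C)(C)C(C)(C)C)C[C@H](O)C(C)(C)O)[C@H]1C[C@H](OC(=O)[C@@]2(C)OC(=O)[C@@H](CC)C[C@@H]2C)[C@@](C)(O)[C@@H](O)[C@H]1O
F5 | step 18 | 8-O-tert-butyldimethylsilyl ether of 31 | C=C([C@H](O[Si](C)(C)C(C)(C)C)C[C@H](OC(=O)/C(C)=C\C)C(C)(C)O)[C@H]1C[C@H](OC(=O)[C@@]2(C)OC(=O)[C@@H](CC)C[C@@H]2C)[C@@](C)(O)[C@@H](OC(=O)/C(C)=C\C)[C@H]1O
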